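## Structural features

The target is a 1-aryltetralin cyclolignan. Aromatic ring A (C4a–C8a, methoxy on C6, free hydroxyl on C7) is fused to saturated ring B (C1–C4), and a 4-hydroxy-3-methoxyphenyl ring sits on C1. Ring B carries three contiguous stereocentres: C1 (S, aryl), C2 (R, acetoxymethyl, exocyclic carbon C9) and C3 (R, hydroxymethyl, exocyclic carbon C10). The relationship is 1,2-trans/2,3-trans, so the C1 and C3 substituents are cis and all three can be equatorial. The fragile points are the two electron-rich free phenols, the doubly benzylic C1–H, and a primary acetate lying next to a free primary alcohol, which can migrate or be lost under base. The first difficulty is C1: once C2 is saturated it cannot be epimerised, so it must be set relative to C3 under kinetic control. The second is that C9 and C10 are near-identical carbinol carbons of which only C9 is acylated, so they must differ from the moment they are introduced. The key step exploits the fact that C1 is a single carbon joining ring A carbon C8a, the pendant aryl ring and C2. As the carbon of an aryldiazomethane it can be inserted into the aryl–carbonyl bond of a 1-indanone whose carbonyl carbon becomes C2 and whose α-carbon is C3; C8a is para to the C6 methoxy group, which makes it the migrating terminus.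

## Logic of the disconnections

24 ⇒ 23. The O–Si bond on the C10 oxygen is reconnected. That hydroxyl must stay masked until the acetate is on C9, otherwise two equivalent primary alcohols would compete. The gain is that the last step carries no selectivity problem. The forward unmasking must be non-basic, so that the acetate neither migrates to O10 nor is cleaved, and must tolerate free phenols.

23 ⇒ 22. The acyl C–O bond of the C9 acetate is cut. This leaves one free aliphatic alcohol as the only site to be acylated. The forward step must distinguish that alcohol from two phenolic hydroxyls.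

22 ⇒ 21. C9 is taken back from the alcohol to the ester level. The ester makes C2–H acidic, so C2 can be corrected thermodynamically, and it marks C9 as different from C10. The forward reduction must tolerate two free phenols and the silyl ether.

21 ⇒ 19 by way of 20. The C1–H and C2–H bonds are cut and, in the same operation, the two phenolic O–H bonds are traced back to benzyl ethers. Both remaining ring stereocentres then come from one flat tetrasubstituted alkene, so C3 is the only stereochemical information needed. Two stereocentres and two protecting groups leave the problem at once. The forward step needs syn delivery of hydrogen to the face opposite the C3 side chain, then base inversion of C2 alone.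

19 ⇒ 16 by way of 18 and 17. The C2–C9 bond is cut. The C2 carbonyl of 16 is the natural anchor for the missing carbon, and enolisation toward C1 deletes the uncontrolled C1 centre. The forward steps need enolisation toward C1 only (toward C3 would epimerise it or expel the β-silyloxy group) and carbonylation of a hindered enol triflate.

16 ⇒ 12 + 15. C1–C2 and C1–C8a are cut. The tetralin divides into an indanone holding the only centre that needs external asymmetric control and an achiral benzylic one-carbon unit, which makes the route convergent. The forward step demands migration of C8a in preference to the α-carbon, a single insertion, and retention of the C3 configuration.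

15 ⇒ 13 by way of 14. The two nitrogen atoms are removed and the carbon returns to the aldehyde level. The forward dehydrogenation must be cold and neutral because the electron-rich diazoalkane is short-lived.

12 ⇒ 10 by way of 11. The aryl–carbonyl bond of the five-membered ring is cut. This bond is temporary: it is the one that migrates in the key step. The forward closure must occur para to the methoxy group without racemising the α-centre or stripping the benzyl and silyl ethers.

10 ⇒ 5 by way of 9, 8, 7 and 6. The C3–C10 bond, the O–Si bond and the acyl–auxiliary bond are cut. This is the one centre made with external control, by a one-carbon electrophile on a chelated enolate. A benzyl ether on O10 would be one step shorter but would be hydrogenolysed in step 12, and the freed alcohol would lactonise onto the cis ester of 20; the silyl ether corrects this.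

5 ⇒ 2 + 3 by way of 4, and 2 ⇒ 1. The imide N–acyl bond and the phenolic O–benzyl bond are cut, leaving a commercial C6–C3 acid and the auxiliary. The phenol benzyl ether only needs to last until step 12, where its loss is planned.

## Other disconnections considered

Alternative 1: The cut is C2–C3 together with C1–C8a, so ring B is assembled from two identical C6–C3 halves. In the forward step FeCl3 (or a peroxidase with H2O2) would oxidise two molecules of the bromine-blocked cinnamoyl imide A1, which carries the auxiliary antipode that gives C1 and C2 as drawn in A2. The phenoxy radicals would join at C2–C3, ring A of one half would close onto the benzylic carbon of the other (C1–C8a), and tautomerisation would give the trans-1-aryl-1,2-dihydronaphthalene bis-imide A2. In its favour, the whole carbon skeleton, ring B and the trans C1/C2 pair would arise in one step from one monomer, with free phenols throughout. On convergence and on the number of skeleton-building steps it is better than the chosen plan, and it is its equal in starting from a cheap C6–C3 feedstock. Against it here: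
- Radical–radical coupling would be expected to give regioisomeric and open-chain dimers beside A2.
- Auxiliary control over such a coupling is weak.
- A2 would still need saturation of C3=C4, removal of two bromines, and differentiation of two acyl groups at the same oxidation level, one to end as the C9 acetate and the other as the free C10 alcohol.

In the chosen plan that differentiation is built into 19 (ester against silyl ether), and C1 is set by a closed-shell, substrate-controlled hydrogenation. Mechanistically the alternative is radical and the chosen plan polar. Overall length would probably be similar, because the end game from A2 is long.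

Alternative 2: The cut is C4a–C8a and C5–C6, so ring A is dismantled and an open-chain dienyne A3 carries the preset C1–C3 triad. In the forward step [Rh(cod)Cl]2 with AgSbF6 would promote intramolecular [4+2] addition of the silyloxydiene to the terminal alkyne. This would close ring B and a non-aromatic ring A, which DDQ would dehydrogenate in the same pot to the protected target A4. In its favour, A4 already carries the acetate and needs only two deprotections, so the end game is shorter than that of the chosen plan and better on that point. It is also better in rings closed per step (two against one). In principle it is the equal or better on stereochemistry, since nothing rests on the facial selectivity of a hydrogenation. Against it here: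
- It builds an aromatic ring that 1 supplies ready-made.
- A3 needs an acyclic stereotriad including an allylic, benzylic C1, a geometrically defined and hydrolytically labile 1-methoxy-2-silyloxydiene, and an acetate that must survive the cationic rhodium and silver catalyst system.
- DDQ would meet two electron-rich benzyl ethers and the doubly benzylic C1–H that aromatisation creates.

The stereochemical burden is moved to acyclic control, not removed, and the linear sequence to A3 would make the whole route longer.

Alternative 3: The cut is C4a–C4 and C4–C3, with carbon monoxide as C4. In the forward step zerovalent palladium (from Pd(OAc)2 and a wide-bite-angle bisphosphine) would insert into the C–Br bond of the bromoarene ester A5. CO would insert, and the acyl group would be transferred to the zinc enolate carbon (C3), closing ring B as the β-keto ester A6. In its favour, C1 and C2 could be set in the open chain and C3 is adjustable as a β-keto ester. The two side-chain carbons are differentiated from the start, which equals the chosen plan. No diazo compound is needed, so it is better in operational safety. Against it here: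
- The C4 ketone sits where the target has a methylene and must be erased beside a doubly benzylic C1.
- The differentiation is inverted (ester on C3, silyl ether on C2), so a protecting-group exchange would be needed.
- Direct enolate arylation without CO uptake would close a five-membered ring.
- O-acylation could compete with C-acylation.

In the chosen plan the carbonyl of 16 lies exactly where a carbon must be attached; in the alternative it lies where nothing is needed. Stereocontrol would be comparable, and the step count probably higher by the deoxygenation and the exchange.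

Key step: step 9

Remarks on the chemistry:
- Compounds 1 and 13 are taken as commercial; they are the dihydro derivative of ferulic acid and the benzyl ether of vanillin.
- Compound 16 is drawn as its 1,3-cis isomer; its C1 configuration is immaterial because step 10 removes it.
- The descriptor at the auxiliary-derived centre changes from S (7–12, 16, 18) to R (19–24) through CIP priorities only, not through inversion.

## Steps

Step 1
Reactants: 1 3-(4-hydroxy-3-methoxyphenyl)propanoic acid
Product: 2 3-[4-(benzyloxy)-3-methoxyphenyl]propanoic acid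
Conditions: BnBr, NaOH, EtOH/H2O, reflux; then aq. HCl
Reagents that add atoms: benzyl bromide, BrCc1ccccc1
Why: Williamson ether synthesis; the phenoxide is far more nucleophilic than the carboxylate in aqueous ethanol, and any benzyl ester formed is saponified in situ by the excess hydroxide.

Step 2
Reactants: 2 3-[4-(benzyloxy)-3-methoxyphenyl]propanoic acid; 3 (4R)-4-benzyl-1,3-oxazolidin-2-one
Product: 5 (4R)-4-benzyl-3-{3-[4-(benzyloxy)-3-methoxyphenyl]propanoyl}-1,3-oxazolidin-2-one, via mixed pivalic anhydride 4 (not isolated)
Conditions: t-BuCOCl, Et3N, THF, −20 °C; then LiCl, 3, −20 °C → rt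
Reagents that add atoms: none
Why: N-acylation of the oxazolidinone through a mixed anhydride with LiCl/Et3N activation; the auxiliary attacks the less hindered acyl carbon of 4, and no stereocentre is formed.

Step 3
Reactants: 5 (4R)-4-benzyl-3-{3-[4-(benzyloxy)-3-methoxyphenyl]propanoyl}-1,3-oxazolidin-2-one
Product: 7 (4R)-4-benzyl-3-[(2S)-3-[4-(benzyloxy)-3-methoxyphenyl]-2-(hydroxymethyl)propanoyl]-1,3-oxazolidin-2-one, via chlorotitanium Z-enolate 6 (not isolated)
Conditions: TiCl4, i-Pr2NEt, CH2Cl2, 0 °C; then 1,3,5-trioxane, TiCl4, 0 °C; aq. NH4Cl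
Reagents that add atoms: 1,3,5-trioxane, C1OCOCO1
Why: Evans titanium-enolate hydroxymethylation (aldol-type addition to a TiCl4-activated formaldehyde equivalent). The chelated Z-enolate 6 is attacked on the face away from the benzyl group of the auxiliary, which sets the new centre as S. Hydroxymethylation is chosen over benzyloxymethylation so that the oxygen can carry a group that survives step 12.

Step 4
Reactants: 7 (4R)-4-benzyl-3-[(2S)-3-[4-(benzyloxy)-3-methoxyphenyl]-2-(hydroxymethyl)propanoyl]-1,3-oxazolidin-2-one
Product: 8 (4R)-4-benzyl-3-[(2S)-3-[4-(benzyloxy)-3-methoxyphenyl]-2-{[(tert-butyldiphenylsilyl)oxy]methyl}propanoyl]-1,3-oxazolidin-2-one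
Conditions: TBDPSCl, imidazole, CH2Cl2, 0 °C → rt
Reagents that add atoms: tert-butyl(chloro)diphenylsilane, CC(C)(C)[Si](Cl)(c1ccccc1)c1ccccc1
Why: Silyl ether formation on a primary alcohol with imidazole as base and nucleophilic catalyst; the bulky silyl ether should tolerate the Lewis acids, hydrogenation, methoxide and hydride that follow.

Step 5
Reactants: 8 (4R)-4-benzyl-3-[(2S)-3-[4-(benzyloxy)-3-methoxyphenyl]-2-{[(tert-butyldiphenylsilyl)oxy]methyl}propanoyl]-1,3-oxazolidin-2-one
Product: 10 (2S)-3-[4-(benzyloxy)-3-methoxyphenyl]-2-{[(tert-butyldiphenylsilyl)oxy]methyl}propanoic acid, via peroxy acid 9 (not isolated)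
Conditions: LiOH, H2O2, THF/H2O, 0 °C; then aq. Na2SO3; aq. HCl to pH 3
Reagents that add atoms: hydrogen peroxide, OO
Why: Evans auxiliary cleavage with lithium hydroperoxide; the α-effect nucleophile attacks the exocyclic imide carbonyl and is too weakly basic to epimerise the α-centre or expel the β-silyloxy group. Sulfite reduces peroxy acid 9 to the acid, and the auxiliary is recovered.

Step 6
Reactants: 10 (2S)-3-[4-(benzyloxy)-3-methoxyphenyl]-2-{[(tert-butyldiphenylsilyl)oxy]methyl}propanoic acid
Product: 12 (2S)-6-(benzyloxy)-2-{[(tert-butyldiphenylsilyl)oxy]methyl}-5-methoxy-2,3-dihydro-1H-inden-1-one, via acid chloride 11 (not isolated)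
Conditions: (COCl)2, DMF (cat.), CH2Cl2, 0 °C → rt; evaporate; then SnCl4, CH2Cl2, −78 → −30 °C
Reagents that add atoms: none
Why: Intramolecular Friedel–Crafts acylation closing the five-membered ring at the position para to the methoxy group; the other ortho position is flanked by the methoxy group. Low temperature and the absence of base should protect the α-centre and both ethers.

Step 7
Reactants: 13 4-(benzyloxy)-3-methoxybenzaldehyde
Product: 14 (E)-[4-(benzyloxy)-3-methoxybenzylidene]hydrazine
Conditions: N2H4·H2O (10 equiv), EtOH, 0 °C → rt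
Reagents that add atoms: hydrazine hydrate, NN.O
Why: Hydrazone formation by condensation; the large excess of hydrazine suppresses azine formation.

Step 8
Reactants: 14 (E)-[4-(benzyloxy)-3-methoxybenzylidene]hydrazine
Product: 15 [4-(benzyloxy)-3-methoxyphenyl]diazomethane (cold solution, used at once)
Conditions: MnO2 (activated), MgSO4, CH2Cl2, 0 °C, dark; filter cold
Reagents that add atoms: none
Why: Dehydrogenation of a hydrazone to the diazoalkane with MnO2, a standard oxidation for unstabilised aryldiazomethanes; filtration gives a neutral, salt-free solution suited to Lewis acid catalysis.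

Step 9
Reactants: 12 (2S)-6-(benzyloxy)-2-{[(tert-butyldiphenylsilyl)oxy]methyl}-5-methoxy-2,3-dihydro-1H-inden-1-one; 15 [4-(benzyloxy)-3-methoxyphenyl]diazomethane
Product: 16 (1S,3S)-7-(benzyloxy)-1-[4-(benzyloxy)-3-methoxyphenyl]-3-{[(tert-butyldiphenylsilyl)oxy]methyl}-6-methoxy-3,4-dihydronaphthalen-2(1H)-one
Conditions: Sc(OTf)3 (10 mol%), toluene/CH2Cl2, −78 → 0 °C; 15 (1.5 equiv) added slowly
Reagents that add atoms: none
Why: Sc(OTf)3 binds the carbonyl of 12 and the nucleophilic diazo carbon of 15 adds to it, giving a β-oxido diazonium species with the C–N bond anti to a migrating group. Loss of N2 is coupled to a 1,2-shift of the ring A carbon (indanone C7a, the future C8a), so the diazo carbon ends between ring A and the carbonyl and C1–C2 and C1–C8a are formed. The closest known reaction type is the Lewis-acid-catalysed diazoalkane–ketone homologation (Tiffeneau–Demjanov type), established for cycloalkanones with aryldiazomethanes and, with aryl migration, for benzo-fused ketones. Ring B is closed by one-carbon expansion of the five-membered ring through a bridged, phenonium-like transition state, not by an end-to-end cyclisation. The step needs aryl over alkyl migration: the migrating carbon is para to the C6 methoxy group, which stabilises the bridged transition state, whereas the competing α-carbon is a hindered secondary centre bearing an inductively withdrawing silyloxymethyl group. The new C1 centre is not controlled here; it is doubly benzylic and α to the ketone, should form as an equilibrating mixture or enol, and is erased in step 10 and reset from C3 in step 12. C3 takes no part in bond making and should be retained, because the medium is cold and non-basic and enolisation of the product is drawn toward C1. A second insertion is disfavoured because the α-aryl ketone is more hindered and largely enolised.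

Step 10
Reactants: 16 (1S,3S)-7-(benzyloxy)-1-[4-(benzyloxy)-3-methoxyphenyl]-3-{[(tert-butyldiphenylsilyl)oxy]methyl}-6-methoxy-3,4-dihydronaphthalen-2(1H)-one
Product: 18 (3S)-7-(benzyloxy)-1-[4-(benzyloxy)-3-methoxyphenyl]-3-{[(tert-butyldiphenylsilyl)oxy]methyl}-6-methoxy-3,4-dihydronaphthalen-2-yl trifluoromethanesulfonate, via potassium enolate 17 (not isolated)
Conditions: KN(SiMe3)2 (1.0 equiv), THF, −78 °C; then PhNTf2, −78 → 0 °C
Reagents that add atoms: N-phenylbis(trifluoromethanesulfonimide), O=S(=O)(N(c1ccccc1)S(=O)(=O)C(F)(F)F)C(F)(F)F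
Why: Enol triflate formation by O-sulfonylation of an enolate. C1–H, flanked by two arenes and the carbonyl, is far more acidic than C3–H, so enolate 17 forms toward C1; this deletes the uncontrolled C1 centre and avoids epimerisation or β-elimination at C3.

Step 11
Reactants: 18 (3S)-7-(benzyloxy)-1-[4-(benzyloxy)-3-methoxyphenyl]-3-{[(tert-butyldiphenylsilyl)oxy]methyl}-6-methoxy-3,4-dihydronaphthalen-2-yl trifluoromethanesulfonate
Product: 19 methyl (3R)-7-(benzyloxy)-1-[4-(benzyloxy)-3-methoxyphenyl]-3-{[(tert-butyldiphenylsilyl)oxy]methyl}-6-methoxy-3,4-dihydronaphthalene-2-carboxylate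
Conditions: CO (1 atm), Pd(OAc)2 (5 mol%), dppp (6 mol%), Et3N, MeOH/DMF, 60 °C
Reagents that add atoms: carbon monoxide, [C-]#[O+]; methanol, CO
Why: Palladium-catalysed alkoxycarbonylation of an enol triflate: oxidative addition of zerovalent palladium, CO insertion and methanolysis of the acyl–palladium bond. C9 enters at the ester level, which later makes C2 epimerisable and keeps C9 distinct from C10.

Step 12
Reactants: 19 methyl (3R)-7-(benzyloxy)-1-[4-(benzyloxy)-3-methoxyphenyl]-3-{[(tert-butyldiphenylsilyl)oxy]methyl}-6-methoxy-3,4-dihydronaphthalene-2-carboxylate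
Product: 21 methyl (1S,2R,3R)-3-{[(tert-butyldiphenylsilyl)oxy]methyl}-7-hydroxy-1-(4-hydroxy-3-methoxyphenyl)-6-methoxy-1,2,3,4-tetrahydronaphthalene-2-carboxylate, via all-cis methyl ester 20 (not isolated)
Conditions: H2 (10 bar), 10% Pd/C, EtOAc/MeOH, rt; filter; then NaOMe (3 equiv), MeOH, rt; AcOH
Reagents that add atoms: none
Why: Heterogeneous catalytic hydrogenation followed by base epimerisation. Allylic 1,2-strain with the ester places the C3 side chain pseudo-axial, so H2 should add syn to the opposite face and fix C1 (S, aryl cis to the C3 group) and C2 as the all-cis ester 20; the two aryl benzyl ethers are hydrogenolysed in the same operation and the silyl ether stays. Methoxide then inverts only the acidic C2 centre to the all-equatorial 1,2-trans/2,3-trans ester 21.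

Step 13
Reactants: 21 methyl (1S,2R,3R)-3-{[(tert-butyldiphenylsilyl)oxy]methyl}-7-hydroxy-1-(4-hydroxy-3-methoxyphenyl)-6-methoxy-1,2,3,4-tetrahydronaphthalene-2-carboxylate
Product: 22 4-[(1S,2R,3R)-3-{[(tert-butyldiphenylsilyl)oxy]methyl}-7-hydroxy-2-(hydroxymethyl)-6-methoxy-1,2,3,4-tetrahydronaphthalen-1-yl]-2-methoxyphenol
Conditions: LiAlH4 (excess), THF, 0 °C → rt; aq. potassium sodium tartrate (KNaC4H4O6)
Reagents that add atoms: none
Why: Ester reduction with LiAlH4; the excess covers the two phenols, no stereocentre is touched and the silyl ether is inert at this temperature.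

Step 14
Reactants: 22 4-[(1S,2R,3R)-3-{[(tert-butyldiphenylsilyl)oxy]methyl}-7-hydroxy-2-(hydroxymethyl)-6-methoxy-1,2,3,4-tetrahydronaphthalen-1-yl]-2-methoxyphenol
Product: 23 [(1S,2R,3R)-3-{[(tert-butyldiphenylsilyl)oxy]methyl}-7-hydroxy-1-(4-hydroxy-3-methoxyphenyl)-6-methoxy-1,2,3,4-tetrahydronaphthalen-2-yl]methyl acetate
Conditions: Novozym 435 (immobilised Candida antarctica lipase B), vinyl acetate, THF/t-BuOMe, 40 °C
Reagents that add atoms: vinyl acetate, C=COC(C)=O
Why: Lipase-catalysed transesterification; the acetyl-enzyme is attacked by aliphatic alcohols but not by phenols, and vinyl acetate makes the transfer irreversible through tautomerisation of the leaving enol. O10 is silylated, so the C9 hydroxyl is the only aliphatic alcohol present.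

Step 15
Reactants: 23 [(1S,2R,3R)-3-{[(tert-butyldiphenylsilyl)oxy]methyl}-7-hydroxy-1-(4-hydroxy-3-methoxyphenyl)-6-methoxy-1,2,3,4-tetrahydronaphthalen-2-yl]methyl acetate
Product: 24 [(1S,2R,3R)-7-hydroxy-1-(4-hydroxy-3-methoxyphenyl)-3-(hydroxymethyl)-6-methoxy-1,2,3,4-tetrahydronaphthalen-2-yl]methyl acetate
Conditions: HF·pyridine, pyridine, THF, 0 °C → rt
Reagents that add atoms: none
Why: Fluoride-mediated desilylation in a buffered acidic medium; no alkoxide is generated, so the acetate should neither migrate to O10 nor be cleaved, and the phenols are untouched.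

## Compound list

1 | 3-(4-hydroxy-3-methoxyphenyl)propanoic acid | COc1cc(CCC(=O)O)ccc1O | starting material
2 | 3-[4-(benzyloxy)-3-methoxyphenyl]propanoic acid | COc1cc(CCC(=O)O)ccc1OCc1ccccc1 | intermediate
3 | (4R)-4-benzyl-1,3-oxazolidin-2-one | O=C1N[C@H](Cc2ccccc2)CO1 | starting material
4 | 3-[4-(benzyloxy)-3-methoxyphenyl]propanoic pivalic anhydride | COc1cc(CCC(=O)OC(=O)C(C)(C)C)ccc1OCc1ccccc1 | intermediate (not isolated)
5 | (4R)-4-benzyl-3-{3-[4-(benzyloxy)-3-methoxyphenyl]propanoyl}-1,3-oxazolidin-2-one | COc1cc(CCC(=O)N2[C@H](Cc3ccccc3)COC2=O)ccc1OCc1ccccc1 | intermediate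
6 | trichlorotitanium (Z)-enolate of 5 | COc1cc(C/C=C(\O[Ti](Cl)(Cl)Cl)N2[C@H](Cc3ccccc3)COC2=O)ccc1OCc1ccccc1 | intermediate (not isolated)
7 | (4R)-4-benzyl-3-[(2S)-3-[4-(benzyloxy)-3-methoxyphenyl]-2-(hydroxymethyl)propanoyl]-1,3-oxazolidin-2-one | COc1cc(C[C@@H](CO)C(=O)N2[C@H](Cc3ccccc3)COC2=O)ccc1OCc1ccccc1 | intermediate
8 | (4R)-4-benzyl-3-[(2S)-3-[4-(benzyloxy)-3-methoxyphenyl]-2-{[(tert-butyldiphenylsilyl)oxy]methyl}propanoyl]-1,3-oxazolidin-2-one | COc1cc(C[C@@H](CO[Si](c2ccccc2)(c2ccccc2)C(C)(C)C)C(=O)N2[C@H](Cc3ccccc3)COC2=O)ccc1OCc1ccccc1 | intermediate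
9 | (2S)-3-[4-(benzyloxy)-3-methoxyphenyl]-2-{[(tert-butyldiphenylsilyl)oxy]methyl}propaneperoxoic acid | COc1cc(C[C@@H](CO[Si](c2ccccc2)(c2ccccc2)C(C)(C)C)C(=O)OO)ccc1OCc1ccccc1 | intermediate (not isolated)
10 | (2S)-3-[4-(benzyloxy)-3-methoxyphenyl]-2-{[(tert-butyldiphenylsilyl)oxy]methyl}propanoic acid | COc1cc(C[C@@H](CO[Si](c2ccccc2)(c2ccccc2)C(C)(C)C)C(=O)O)ccc1OCc1ccccc1 | intermediate
11 | (2S)-3-[4-(benzyloxy)-3-methoxyphenyl]-2-{[(tert-butyldiphenylsilyl)oxy]methyl}propanoyl chloride | COc1cc(C[C@@H](CO[Si](c2ccccc2)(c2ccccc2)C(C)(C)C)C(=O)Cl)ccc1OCc1ccccc1 | intermediate (not isolated)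
12 | (2S)-6-(benzyloxy)-2-{[(tert-butyldiphenylsilyl)oxy]methyl}-5-methoxy-2,3-dihydro-1H-inden-1-one | O=C1c2cc(OCc3ccccc3)c(OC)cc2C[C@H]1CO[Si](c1ccccc1)(c1ccccc1)C(C)(C)C | intermediate
13 | 4-(benzyloxy)-3-methoxybenzaldehyde | COc1cc(C=O)ccc1OCc1ccccc1 | starting material
14 | (E)-[4-(benzyloxy)-3-methoxybenzylidene]hydrazine | COc1cc(/C=N/N)ccc1OCc1ccccc1 | intermediate
15 | [4-(benzyloxy)-3-methoxyphenyl]diazomethane | [N-]=[N+]=Cc1ccc(OCc2ccccc2)c(OC)c1 | intermediate
16 | (1S,3S)-7-(benzyloxy)-1-[4-(benzyloxy)-3-methoxyphenyl]-3-{[(tert-butyldiphenylsilyl)oxy]methyl}-6-methoxy-3,4-dihydronaphthalen-2(1H)-one (1,3-cis isomer drawn; C1 labile) | COc1cc([C@H]2c3cc(OCc4ccccc4)c(OC)cc3C[C@@H](CO[Si](c3ccccc3)(c3ccccc3)C(C)(C)C)C2=O)ccc1OCc1ccccc1 | intermediate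
17 | potassium enolate of 16 (C1=C2 enolate, 3S) | COc1cc(C2=C([O-])[C@H](CO[Si](c3ccccc3)(c3ccccc3)C(C)(C)C)Cc3cc(OC)c(OCc4ccccc4)cc32)ccc1OCc1ccccc1.[K+] | intermediate (not isolated)
18 | (3S)-7-(benzyloxy)-1-[4-(benzyloxy)-3-methoxyphenyl]-3-{[(tert-butyldiphenylsilyl)oxy]methyl}-6-methoxy-3,4-dihydronaphthalen-2-yl trifluoromethanesulfonate | COc1cc(C2=C(OS(=O)(=O)C(F)(F)F)[C@H](CO[Si](c3ccccc3)(c3ccccc3)C(C)(C)C)Cc3cc(OC)c(OCc4ccccc4)cc32)ccc1OCc1ccccc1 | intermediate
19 | methyl (3R)-7-(benzyloxy)-1-[4-(benzyloxy)-3-methoxyphenyl]-3-{[(tert-butyldiphenylsilyl)oxy]methyl}-6-methoxy-3,4-dihydronaphthalene-2-carboxylate | COc1cc(C2=C(C(=O)OC)[C@H](CO[Si](c3ccccc3)(c3ccccc3)C(C)(C)C)Cc3cc(OC)c(OCc4ccccc4)cc32)ccc1OCc1ccccc1 | intermediate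
20 | methyl (1S,2S,3R)-3-{[(tert-butyldiphenylsilyl)oxy]methyl}-7-hydroxy-1-(4-hydroxy-3-methoxyphenyl)-6-methoxy-1,2,3,4-tetrahydronaphthalene-2-carboxylate (all-cis) | COc1cc([C@H]2c3cc(O)c(OC)cc3C[C@@H](CO[Si](c3ccccc3)(c3ccccc3)C(C)(C)C)[C@H]2C(=O)OC)ccc1O | intermediate (not isolated)
21 | methyl (1S,2R,3R)-3-{[(tert-butyldiphenylsilyl)oxy]methyl}-7-hydroxy-1-(4-hydroxy-3-methoxyphenyl)-6-methoxy-1,2,3,4-tetrahydronaphthalene-2-carboxylate | COc1cc([C@H]2c3cc(O)c(OC)cc3C[C@@H](CO[Si](c3ccccc3)(c3ccccc3)C(C)(C)C)[C@@H]2C(=O)OC)ccc1O | intermediate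
22 | 4-[(1S,2R,3R)-3-{[(tert-butyldiphenylsilyl)oxy]methyl}-7-hydroxy-2-(hydroxymethyl)-6-methoxy-1,2,3,4-tetrahydronaphthalen-1-yl]-2-methoxyphenol | COc1cc([C@H]2c3cc(O)c(OC)cc3C[C@@H](CO[Si](c3ccccc3)(c3ccccc3)C(C)(C)C)[C@@H]2CO)ccc1O | intermediate
23 | [(1S,2R,3R)-3-{[(tert-butyldiphenylsilyl)oxy]methyl}-7-hydroxy-1-(4-hydroxy-3-methoxyphenyl)-6-methoxy-1,2,3,4-tetrahydronaphthalen-2-yl]methyl acetate | COc1cc([C@H]2c3cc(O)c(OC)cc3C[C@@H](CO[Si](c3ccccc3)(c3ccccc3)C(C)(C)C)[C@@H]2COC(C)=O)ccc1O | intermediate
24 | [(1S,2R,3R)-7-hydroxy-1-(4-hydroxy-3-methoxyphenyl)-3-(hydroxymethyl)-6-methoxy-1,2,3,4-tetrahydronaphthalen-2-yl]methyl acetate | COc1cc([C@H]2c3cc(O)c(OC)cc3C[C@@H](CO)[C@@H]2COC(C)=O)ccc1O | target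

## Step count and risks

Total: 15 steps. Longest linear sequence: 13 steps (steps 1–6, then 9–15); steps 7–8 form the two-step side branch.

Step 9 (key step). The most likely failure is slow addition to the carbonyl. The ketone is deactivated by the para methoxy group and shielded by the α-substituent, so decomposition of the electron-rich diazoalkane (dimerisation, protonation) could outrun insertion. Migration of the α-carbon in place of C8a, or closure to an epoxide, are secondary risks. Fallback: from 12, homologation with Me3SiCHN2 and BF3·OEt2 (CH2Cl2, −78 °C), a less hindered diazoalkane for which aryl migration in 1-indanones is established, would give (3S)-7-(benzyloxy)-3-{[(tert-butyldiphenylsilyl)oxy]methyl}-6-methoxy-1-(trimethylsilyl)-3,4-dihydronaphthalen-2(1H)-one F1. F1 loses silicon on work-up to give (3S)-7-(benzyloxy)-3-{[(tert-butyldiphenylsilyl)oxy]methyl}-6-methoxy-3,4-dihydronaphthalen-2(1H)-one F2. Palladium-catalysed enolate α-arylation of F2 at the more acidic C1 with commercial 1-(benzyloxy)-4-bromo-2-methoxybenzene (Pd(OAc)2, a biaryl dialkylphosphine, K3PO4, toluene, 80 °C) returns to 16.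

Step 12. The most likely failure is sluggish saturation of the tetrasubstituted, conjugated alkene after the fast debenzylation, or incomplete facial selectivity. Partial loss of the silyl ether during the methoxide treatment would lead on to lactonisation. Fallback: from 19, dissolving-metal conjugate reduction with Mg in MeOH (electron transfer, with axial protonation at C1 anti to the C3 side chain and in situ equilibration of C2 by the Mg(OMe)2 formed) would spare the benzyl ethers and give methyl (1S,2R,3R)-7-(benzyloxy)-1-[4-(benzyloxy)-3-methoxyphenyl]-3-{[(tert-butyldiphenylsilyl)oxy]methyl}-6-methoxy-1,2,3,4-tetrahydronaphthalene-2-carboxylate F3. Hydrogenolysis of F3 (H2, 1 atm, Pd/C, EtOAc) returns to 21.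

Step 14. The most likely failure is stalled acyl transfer, because the C9 hydroxymethyl group is flanked by two substituted ring carbons and a bulky silyl ether; acylation of a phenol is less likely. Fallback: from 22, exhaustive acetylation (Ac2O, pyridine, DMAP) would give 4-[(1S,2R,3R)-7-acetoxy-2-(acetoxymethyl)-3-{[(tert-butyldiphenylsilyl)oxy]methyl}-6-methoxy-1,2,3,4-tetrahydronaphthalen-1-yl]-2-methoxyphenyl acetate F4. Selective aminolysis of the two aryl acetates of F4 with pyrrolidine (CH2Cl2, rt), which leaves primary alkyl acetates intact, returns to 23.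

Step 6. The most likely failure is partial racemisation of the α-centre through enolisation of the acid chloride or of the SnCl4-bound ketone. Lewis-acid cleavage of the aryl benzyl ether (chelation with the neighbouring methoxy group) and β-elimination of the silyloxy group are further risks. Fallback: from 10, bromination para to the methoxy group (NBS, MeCN, 0 °C) would give (2S)-3-[5-(benzyloxy)-2-bromo-4-methoxyphenyl]-2-{[(tert-butyldiphenylsilyl)oxy]methyl}propanoic acid F5. Amide coupling with MeNHOMe·HCl (EDC·HCl, i-Pr2NEt, CH2Cl2) would give (2S)-3-[5-(benzyloxy)-2-bromo-4-methoxyphenyl]-2-{[(tert-butyldiphenylsilyl)oxy]methyl}-N-methoxy-N-methylpropanamide F6. Bromine–lithium exchange on F6 (t-BuLi, THF, −78 °C) and closure of the aryllithium onto the amide (Parham cyclisation) returns to 12; the tetrahedral chelate masks the ketone until the quench, so no acid or enolisable ketone is present during ring closure.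

## Further compounds

F1 | step 9 | (3S)-7-(benzyloxy)-3-{[(tert-butyldiphenylsilyl)oxy]methyl}-6-methoxy-1-(trimethylsilyl)-3,4-dihydronaphthalen-2(1H)-one | O=C1C([Si](C)(C)C)c2cc(OCc3ccccc3)c(OC)cc2C[C@H]1CO[Si](c1ccccc1)(c1ccccc1)C(C)(C)C
F2 | step 9 | (3S)-7-(benzyloxy)-3-{[(tert-butyldiphenylsilyl)oxy]methyl}-6-methoxy-3,4-dihydronaphthalen-2(1H)-one | O=C1Cc2cc(OCc3ccccc3)c(OC)cc2C[C@H]1CO[Si](c1ccccc1)(c1ccccc1)C(C)(C)C
F3 | step 12 | methyl (1S,2R,3R)-7-(benzyloxy)-1-[4-(benzyloxy)-3-methoxyphenyl]-3-{[(tert-butyldiphenylsilyl)oxy]methyl}-6-methoxy-1,2,3,4-tetrahydronaphthalene-2-carboxylate | COc1cc([C@H]2c3cc(OCc4ccccc4)c(OC)cc3C[C@@H](CO[Si](c3ccccc3)(c3ccccc3)C(C)(C)C)[C@@H]2C(=O)OC)ccc1OCc1ccccc1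
F4 | step 14 | 4-[(1S,2R,3R)-7-acetoxy-2-(acetoxymethyl)-3-{[(tert-butyldiphenylsilyl)oxy]methyl}-6-methoxy-1,2,3,4-tetrahydronaphthalen-1-yl]-2-methoxyphenyl acetate | COc1cc([C@H]2c3cc(OC(C)=O)c(OC)cc3C[C@@H](CO[Si](c3ccccc3)(c3ccccc3)C(C)(C)C)[C@@H]2COC(C)=O)ccc1OC(C)=O
F5 | step 6 | (2S)-3-[5-(benzyloxy)-2-bromo-4-methoxyphenyl]-2-{[(tert-butyldiphenylsilyl)oxy]methyl}propanoic acid | COc1cc(C[C@@H](CO[Si](c2ccccc2)(c2ccccc2)C(C)(C)C)C(=O)O)c(Br)cc1OCc1ccccc1
F6 | step 6 | (2S)-3-[5-(benzyloxy)-2-bromo-4-methoxyphenyl]-2-{[(tert-butyldiphenylsilyl)oxy]methyl}-N-methoxy-N-methylpropanamide | COc1cc(C[C@@H](CO[Si](c2ccccc2)(c2ccccc2)C(C)(C)C)C(=O)N(C)OC)c(Br)cc1OCc1ccccc1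
A1 | alternative 1 | 4-benzyl-3-[(2E)-3-(3-bromo-4-hydroxy-5-methoxyphenyl)prop-2-enoyl]-1,3-oxazolidin-2-one (auxiliary stereocentres left unspecified in the SMILES of A1 and A2) | COc1cc(/C=C/C(=O)N2C(Cc3ccccc3)COC2=O)cc(Br)c1O
A2 | alternative 1 | trans-1-aryl-1,2-dihydronaphthalene-2,3-dicarbonyl bis-imide (Br at C8 and C5′) | COc1cc([C@H]2c3c(Br)c(O)c(OC)cc3C=C(C(=O)N3C(Cc4ccccc4)COC3=O)[C@@H]2C(=O)N2C(Cc3ccccc3)COC2=O)cc(Br)c1O
A3 | alternative 2 | open-chain (1Z,3E)-1-methoxy-2-silyloxydiene–terminal alkyne carrying the C1–C3 triad (C2 acetoxymethyl, C3 benzyloxymethyl, C1 4-benzyloxy-3-methoxyphenyl) | COc1cc([C@@H](/C=C/C(O[Si](C)(C)C(C)(C)C)=C/OC)[C@@H](COC(C)=O)[C@H](COCc2ccccc2)CC#C)ccc1OCc1ccccc1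
A4 | alternative 2 | fully protected target (C7 tert-butyldimethylsilyl ether, two benzyl ethers) | COc1cc([C@H]2c3cc(O[Si](C)(C)C(C)(C)C)c(OC)cc3C[C@@H](COCc3ccccc3)[C@@H]2COC(C)=O)ccc1OCc1ccccc1
A5 | alternative 3 | tert-butyl 4-[5-(benzyloxy)-2-bromo-4-methoxyphenyl]-4-[4-(benzyloxy)-3-methoxyphenyl]-3-{[(tert-butyldiphenylsilyl)oxy]methyl}butanoate | COc1cc([C@@H](c2cc(OCc3ccccc3)c(OC)cc2Br)[C@@H](CO[Si](c2ccccc2)(c2ccccc2)C(C)(C)C)CC(=O)OC(C)(C)C)ccc1OCc1ccccc1
A6 | alternative 3 | tert-butyl 4-aryl-1-oxotetralin-2-carboxylate with silyloxymethyl on the neighbouring carbon (target numbering: C4 ketone, C3 ester, C2 silyloxymethyl) | COc1cc([C@H]2c3cc(OCc4ccccc4)c(OC)cc3C(=O)[C@@H](C(=O)OC(C)(C)C)[C@@H]2CO[Si](c2ccccc2)(c2ccccc2)C(C)(C)C)ccc1OCc1ccccc1
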